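The numbers in the tables come from a simulation from invented constants.

No rate constant is given for this system, so two working constants have to be read from the earlier runs: a time for the solid substrate and a share for the target.

| flask | solid substrate | partner | remark | time |
|---|---|---|---|---|
| south-east | 0.50 M | 0.090 M | run made earlier |  |
| west | 0.50 M | 0.35 M | run made earlier |  |
| south | 0.50 M | 1.2 M | run made earlier |  |
| dusk | 0.50 M | 0.100 M |  | 8.0 min |
| autumn | 0.50 M | 0.200 M |  | 8.0 min |
| winter | 0.50 M | 0.400 M |  | 8.0 min |
| summer | 0.50 M | 0.800 M |  | 8.0 min |
| noon | 0.50 M | 1.50 M |  | 8.0 min |

| run | time / min | target / % | solid substrate / % |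
|---|---|---|---|
| south-east | 0.833 | 2 | 77 |
| south-east | 1.50 | 2 | 63 |
| south-east | 2.50 | 0 | 44 |
| south-east | 3.00 | 0 | 32 |
| south-east | 4.00 | 2 | 10 |
| west | 0.833 | 0 | 80 |
| west | 1.50 | 1 | 64 |
| west | 2.50 | 5 | 45 |
| west | 3.00 | 1 | 31 |
| west | 4.00 | 4 | 8 |
| south | 0.333 | 0 | 95 |
| south | 1.00 | 3 | 76 |
| south | 2.00 | 5 | 55 |
| south | 3.00 | 11 | 31 |
| south | 4.00 | 12 | 8 |

(standard deviation of a reading: 1.5 percentage points)

- as a solid, counted per litre of solution: solid substrate
- the analysis behind the earlier runs scatters by 1.5 percentage points, standard deviation
- at the start none of the solid substrate is in solution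
- "hardly changes" means that all values lie within two and a half points (for a concentration: within two and a half percent of the largest)

1. amount of target at the end, in percent of the solid substrate charged for dusk, autumn, winter, summer, noon, in this order
2. the course of these numbers from the first flask to the last (falls, then rises / rises, then falls / rises all the way / falls all the way / hardly changes)

At the pace of the south run, the whole solid charge takes 4.21 min. At the pace of the south-east run it takes 4.73 min, although the south run holds 13.3 times as much partner. The solid's time is therefore treated as independent of partner, and 8.0 min lies beyond it, so each flask is reckoned as having used its whole charge.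

Target does depend on partner. At 4.00 min the south run reads 12 % of target with 92.0 % of the solid used, and the ratio of these two readings divided by c(partner) is 0.109 L mol⁻¹. That figure rests on one small reading with a scatter of 1.5 percentage points, so it is the weak link. Averaging the last two south readings reforges it into the capture, a selectivity factor: the share of used solid that becomes target, divided by c(partner), here read as 0.121 L mol⁻¹. The west run did not enter this value; the capture gives it 3.89 % at 4.00 min, against 4 % read.

Target at the end is then the capture times c(partner), taking target as steady once the solid has dissolved, since no reading goes past 4.00 min. This reckoning gives 1.21 % for dusk, 4.83 % for winter and 18.1 % for noon, a row that rises from flask to flask.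

The forecast, reading “a fixed fraction of substrate going to target”, gives 1.3 %, 2.6 %, 5 %, 9.5 % and 16.5 %, rises all the way, lower at noon than the reckoning here.

The flasks give 1.21 %, 2.38 %, 4.61 %, 8.60 % and 14.1 %, rises all the way.

    starting material + partner → target (k = 0.00438 L mol⁻¹ s⁻¹)
    starting material ⇌ other conformer (K = 12.0, k = 0.00282 s⁻¹)
    partner + other conformer → isomer of the product A (k = 0.00946 L mol⁻¹ s⁻¹)
    target ⇌ isomer of the product B (K = 6.10, k = 0.00366 s⁻¹)
    2 starting material → homo dimer (k = 0.0532 L mol⁻¹ s⁻¹)
    solid substrate ⇌ starting material, rate k6*(cs6 - [starting material]) while solid is left; crystals form when [starting material] > cs6 (solubility = 0.440 M, k = 0.00538 s⁻¹)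

The capture's 1.21 % stands against 1.21 % in dusk, and its 18.1 % against 14.1 % in noon. In dusk the forward half-life of target into isomer of the product B is 3.2 min, shorter than the 28 min that starting material needs by its step to target at 2.16 min. Between 4.00 min and 8.00 min dusk's target goes from 1.33 % to 1.21 %, while its isomer of the product B goes from 0.555 % to 1.62 %.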